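## Structural features

The target is a diarylmethane: two fully substituted benzene rings, ring A and ring B, are joined through one methylene group (a5–CH2–C8). Ring A is an acylphloroglucinol in which a1 bears the (2R)-2-methylbutanoyl group, a2 and a6 bear free hydroxyls, a3 a methyl group and a4 the only methyl ether of the molecule. Ring B is the aromatic half of a 5,7-dihydroxy-2,2,6-trimethylchroman-4-one, with the pyranone (ring C) fused at C4a and C8a. The single stereocentre is the α-carbon of the side-chain ketone; it has no stereogenic neighbour, so it must be brought in enantiopure and kept away from enolising conditions. Fragile elements are this α-centre, the electron-rich phenols, and ring C, which can open by retro-oxa-Michael reaction and reclose on the other ortho oxygen, exchanging the C6 and C8 substituents. The real difficulty is regiochemical: all twelve ring positions are substituted, the a4 methyl ether must be told apart from four phenolic hydroxyls, the 6-methyl/8-methylene pattern of ring B from its mirror pattern, and a hindered bridge must be forged between two crowded rings. The key step exploits the oxygens on a2, a4 and a6 with the acyl group on a1: a3–a4–a5–a6 has the pattern of a 1,1,3-trioxygenated diene and a1–a2 that of an acyl alkynyl ether, so ring A can be assembled from open-chain pieces with every substituent already in place.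

## Logic of the disconnections

**26 ⇒ 25.** The three benzylic O–C bonds on the a2, C5 and C7 oxygens are cut. These oxygens must be masked through enolate and ketene-acetal chemistry, while the a4 methyl ether must survive the unmasking. Hydrogenolysable masks meet both needs and leave the stereocentre alone. The gain is a precursor with one free, hydrogen-bonded phenol; the demand is a neutral hydrogenolysis that does not reduce the two aryl ketones.

**25 ⇒ 15 + 23 (key).** Bonds a2–a3 and a1–a6 of ring A are cut. Each oxygen of ring A then has a different origin: a4 from an enol ether, a6 from an ester carbonyl, a2 from an ynol ether, so the methyl ether is differentiated without any selective alkylation. The hexasubstituted ring falls into two open-chain partners, and the stereocentre arrives inside 23. The forward step must run neutral and cool, with orientation fixed by donor–acceptor matching.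

**23 ⇒ 18 + 21 (through 22); 18 ⇒ 16 (through 17); 21 ⇒ 19 + 20.** The acyl–alkyne bond is cut, then the amide C–N bond and the vinyl C–O bond. The gain is a purchased chiral acid and two commodity chemicals. The demand is acylation without over-addition or racemisation, and cold handling, because benzyl alkynyl ethers rearrange sigmatropically on heating.

**15 ⇒ 14 ⇒ 12 (through 13).** Two O–Si bonds and the enol O–CH3 bond are cut; these are functional-group changes only, and 12 already holds every carbon of ring A except a1 and a2. The demand is twofold: double enolisation without opening ring C, and O- rather than C-methylation of a substituted β-keto ester, which is why the enol ether is reached through ketal 13.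

**12 ⇒ 10 + 11.** The bond between the bridge methylene and the α-carbon of the keto ester is cut. It joins a natural nucleophile (β-keto ester α-carbon) to a natural electrophile (electron-rich benzylic carbon). The gain is separation of the whole ring B/ring C unit from a five-carbon chain that supplies a3 (with its methyl), a4, a5 and a6. The demand is clean mono-alkylation with a reactive benzylic chloride.

**10 ⇒ 9 ⇒ 8 ⇒ 7 ⇒ 6.** The C–Cl bond, the two O–benzyl bonds and the C8–CH bond are cut. C8 is the only free ring position of 6 and is activated by three oxygens, so a one-carbon electrophile can enter in one place only. Formylation comes before benzylation because the free phenols provide the activation. The demand is reduction of the aldehyde without touching the C4 ketone.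

**6 ⇒ 5 ⇒ 3 + 4.** The two O–CH3 bonds are cut (exchange of masks), then the C4–C4a and O1–C2 bonds of ring C. In 3 the oxygen para to the methyl group is the only free hydroxyl and its two ortho carbons are equivalent, so ring C can close in one way only. A symmetrical triol would offer two competing hydroxyls and give both the 6-methyl and the 8-methyl chromanone. Methyl ethers are used because they survive the strongly acidic acylation; the price is their later exchange for benzyl groups, which must not reopen ring C.

**3 ⇒ 1 (through 2).** The C–O bond para to the methyl group is cut. This position is meta to both methoxy groups and closed to electrophilic substitution, but it is the least hindered C–H, which a sterically governed C–H borylation selects. The gain is a cheap commercial arene.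

## Other disconnections considered

Alternative 1: The cut runs through ring B at C4a–C8a and C5–C6, with ring C added afterwards. Cyclobutenone A2, which already carries the complete ring A on its C4 methylene group, would be heated with benzyl ethynyl ether A3. Electrocyclic opening to the vinylketene, [2+2] addition of the ynol ether, a second four-electron opening and a six-electron closure should give phenol A1. Its new hydroxyl is the future O1 and its single free ring carbon the future C4a; acylation with 4, oxa-Michael closure and hydrogenolysis would finish the synthesis.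
- In its favour: the regiochemistry of this benzannulation with alkoxyalkynes is well established, so on precedent it is the better plan.
- Equal point: A1 has exactly one free hydroxyl and one free carbon, so ring C can close one way only, which matches the chosen plan's control of the 6-methyl/8-methylene pattern through 3.
- Against it: all of ring A, with its stereocentre and four differentiated oxygens, must be built first by classical aromatic chemistry and then attached to a cyclobutenone, so the plan is linear where the chosen one is convergent.
- Against it: the annulation needs roughly 80–120 °C, where A3 is liable to sigmatropic rearrangement, whereas step 14 is designed for room temperature or below.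
- Against it: ring C would be made last, under acidic acylating conditions, in the presence of four benzyl ethers and the enolisable stereocentre.
- Step economy: it is expected to be clearly longer.

Alternative 2: The cut is at C8–C8a and C5–C4a of ring B. The bis(silyloxy)diene A4, carrying an acyl-free ring A, would add through its terminal carbon (future C8) to the β-carbon of bromopyranone A5 (future C8a). The acetal carbon (future C5) would then bond to the bromine-bearing α-carbon (future C4a), and loss of methanol and HBr would aromatise ring B to A6.
- Better point: one step would give the whole chromanone with both phenols free and the 6-methyl/8-methylene pattern fixed by polarity. The chosen plan spends steps 1–3 on that pattern and four more on the bridge carbon.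
- Equal or better point: cyclisations of 1,3-bis(silyloxy)dienes with β-halo or β-oxygenated enones are an established reaction type, so its precedent is at least equal to that of step 14.
- Against it: A6 has hydrogen at a1, so the acyl group and the stereocentre would have to enter late by Friedel–Crafts acylation with an activated form of 16. That means a position between two benzyloxy groups, two free phenols on ring B, and risks of racemisation, O-acylation and debenzylation.
- Against it: the ring A unit inside A4 needs a methylphloroglucinol with one specific oxygen methylated and two benzylated. This is the selective O-alkylation problem that the chosen plan avoids by making the a4 ether from an enol ether.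
- Against it: the β-carbon of A5 belongs to a vinylogous ester and is a weak acceptor, so TiCl4 would probably be needed, which endangers benzyl ethers.
- Overall: shorter on ring B, longer and less safe on ring A and on the stereocentre; about equal in total length.

Alternative 3: The cut is at a5–a6 and a3–a4 of ring A. Cyclobutenone A7 would be heated with the chromanone-bearing methoxyalkyne A8; the same pericyclic cascade as in alternative 1 should insert the alkyne carbons as a5 and a4 and give phenol A9.
- Equal point: it shares the late, convergent construction of ring A, and A8 would be made from 10, so all ring B chemistry is common to both plans.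
- Better points: the regiochemistry rests on a well-precedented cascade; A8 has no pathway for retro-ene or benzyl-type sigmatropic decomposition and is more robust than 23; no silyl ketene acetal has to be made and ring C need not be enolised.
- Against it: A9 carries hydrogen at a1, so the acyl group with the stereocentre must be added afterwards by Friedel–Crafts or Fries chemistry next to a free phenol and a benzyl ether. That costs one or two extra steps and reintroduces the racemisation risk that step 14 avoids by delivering the acyl group intact under neutral conditions.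
- Against it: propargylation of a methoxyacetylide with the hindered chloride 10 and a thermolysis near 100 °C are further demands.
- Overall: better in precedent, equal in convergence, worse in stereochemical safety and in steps after the key step.

Key step: step 14

Assumption: 16 is purchased as the (R)-enantiomer in high enantiomeric purity; the alkene geometries of 14 and 15 and the sp3 centres of 12, 13 and 24 are immaterial because they are erased before 25.

Remark on the structures: the descriptor R is consistent for 16, 18, 23, 25 and 26 (acyl carbon > ethyl > methyl), and no structural error was found. The precursor design is tightened in two places. Ring B is built from 1 rather than from a symmetrical methylphloroglucinol, whose chromanone closure would not fix the 6-methyl/8-methylene pattern. And 23 is made and used cold, because benzyl alkynyl ethers rearrange on moderate heating.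

## Route

Step 1
Reactants: 1 2,6-dimethoxytoluene
Product: 3 3,5-dimethoxy-4-methylphenol, via aryl pinacol boronate 2 (not isolated)
Conditions: B2pin2 (1.0 equiv), [Ir(OMe)(cod)]2 (1.5 mol%), 4,4'-di-tert-butyl-2,2'-bipyridine (3 mol%), THF, 80 °C; then Oxone (2KHSO5·KHSO4·K2SO4), acetone/H2O, 0 °C to rt
Reagents that add atoms: bis(pinacolato)diboron, CC1(C)OB(OC1(C)C)B1OC(C)(C)C(C)(C)O1 (boron present only in 2); potassium peroxymonosulfate from Oxone, [K+].[O-]S(=O)(=O)OO (the phenol oxygen)
Why: Sterically governed iridium-catalysed aromatic C–H borylation should select the C–H para to the methyl group, the only one not ortho to a methoxy group. Oxidation of the C–B bond (aryl shift from boron to oxygen) then gives the phenol in the same flask, a known one-pot borylation/oxidation.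

Step 2
Reactants: 3 3,5-dimethoxy-4-methylphenol; 4 3-methylbut-2-enoic acid
Product: 5 5,7-dimethoxy-2,2,6-trimethylchroman-4-one
Conditions: P2O5 in MeSO3H (Eaton's reagent), 70 °C
Reagents that add atoms: none
Why: Friedel–Crafts acylation ortho to the phenol followed by 6-endo-trig oxa-Michael closure is the standard chromanone synthesis from electron-rich phenols. The two ortho carbons of 3 are equivalent and only one hydroxyl is free, so the 6-methyl pattern is fixed by construction.

Step 3
Reactants: 5 5,7-dimethoxy-2,2,6-trimethylchroman-4-one
Product: 6 5,7-dihydroxy-2,2,6-trimethylchroman-4-one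
Conditions: BBr3 (4 equiv), CH2Cl2, −78 °C to 0 °C; ice/H2O
Reagents that add atoms: none
Why: Lewis-acid cleavage of aryl methyl ethers (bromide attacks the methyl group of the boron-complexed ether), the peri ether being assisted by chelation to the C4 carbonyl. The low temperature is chosen so that the tertiary aryl ether of ring C, whose oxygen is deactivated by conjugation with the ketone, stays closed.

Step 4
Reactants: 6 5,7-dihydroxy-2,2,6-trimethylchroman-4-one
Product: 7 5,7-dihydroxy-2,2,6-trimethyl-4-oxochromane-8-carbaldehyde
Conditions: POCl3, DMF, EtOAc, 0 °C to rt; then H2O, 60 °C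
Reagents that add atoms: N,N-dimethylformamide, CN(C)C=O (formyl carbon); water, O (formyl oxygen)
Why: Vilsmeier–Haack formylation; C8 is the only unsubstituted ring carbon and is activated by two ortho oxygens and one para oxygen, as in formylations of acylphloroglucinols.

Step 5
Reactants: 7 5,7-dihydroxy-2,2,6-trimethyl-4-oxochromane-8-carbaldehyde
Product: 8 5,7-bis(benzyloxy)-2,2,6-trimethyl-4-oxochromane-8-carbaldehyde
Conditions: BnBr (3 equiv), K2CO3, DMF, 60 °C
Reagents that add atoms: benzyl bromide, BrCc1ccccc1
Why: Williamson ether synthesis on both phenols; warming in DMF is needed because each hydroxyl is hydrogen-bonded to a carbonyl group, and K2CO3 is too weak to enolise the chromanone, so ring C should stay closed.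

Step 6
Reactants: 8 5,7-bis(benzyloxy)-2,2,6-trimethyl-4-oxochromane-8-carbaldehyde
Product: 9 5,7-bis(benzyloxy)-8-(hydroxymethyl)-2,2,6-trimethylchroman-4-one
Conditions: NaBH4 (0.5 equiv), THF/MeOH, −20 °C to 0 °C
Reagents that add atoms: none
Why: Chemoselective borohydride reduction; the aldehyde is far more electrophilic than the C4 ketone, which is a vinylogous ester deactivated by three ring oxygens.

Step 7
Reactants: 9 5,7-bis(benzyloxy)-8-(hydroxymethyl)-2,2,6-trimethylchroman-4-one
Product: 10 5,7-bis(benzyloxy)-8-(chloromethyl)-2,2,6-trimethylchroman-4-one
Conditions: SOCl2 (1.2 equiv), CH2Cl2, 0 °C; evaporation, used crude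
Reagents that add atoms: thionyl chloride, O=S(Cl)Cl
Why: Chlorodehydroxylation of a benzylic alcohol with thionyl chloride, easy at a 2,4,6-trioxygenated benzylic carbon; the ring has no free position, so the chloride cannot alkylate itself.

Step 8
Reactants: 10 5,7-bis(benzyloxy)-8-(chloromethyl)-2,2,6-trimethylchroman-4-one; 11 methyl 3-oxopentanoate
Product: 12 methyl 2-{[5,7-bis(benzyloxy)-2,2,6-trimethyl-4-oxochroman-8-yl]methyl}-3-oxopentanoate (racemic)
Conditions: 11 (3 equiv), K2CO3, NaI (10 mol%), acetone, 50 °C
Reagents that add atoms: none
Why: Acetoacetic-ester-type C-alkylation of the β-keto ester enolate with Finkelstein activation of the chloride; excess 11 suppresses dialkylation. The new α-centre is formed racemic and is erased in step 9.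

Step 9
Reactants: 12 methyl 2-{[5,7-bis(benzyloxy)-2,2,6-trimethyl-4-oxochroman-8-yl]methyl}-3-oxopentanoate (racemic)
Product: 14 methyl 2-{[5,7-bis(benzyloxy)-2,2,6-trimethyl-4-oxochroman-8-yl]methyl}-3-methoxypent-2-enoate (E/Z mixture), via dimethyl ketal 13 (not isolated)
Conditions: HC(OMe)3, p-TsOH·H2O (cat.), MeOH, 50 °C; then toluene, 90 °C, MeOH distilled off; Et3N
Reagents that add atoms: trimethyl orthoformate, COC(OC)OC
Why: Acid-catalysed ketalisation with the orthoformate as water scavenger, then thermal loss of methanol to the enol ether, the usual O-methylation of β-keto esters that avoids C-methylation. Both alkene isomers, and any β,γ-unsaturated isomer, converge on the same dienolate in step 10; the conjugated, hindered C4 ketone should not ketalise.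

Step 10
Reactants: 14 methyl 2-{[5,7-bis(benzyloxy)-2,2,6-trimethyl-4-oxochroman-8-yl]methyl}-3-methoxypent-2-enoate (E/Z mixture)
Product: 15 5,7-bis(benzyloxy)-8-{2-[methoxy(trimethylsilyloxy)methylidene]-3-methoxypent-3-en-1-yl}-2,2,6-trimethyl-4-(trimethylsilyloxy)-2H-chromene (geometry mixture)
Conditions: LiN(iPr)2 (LDA, 2.4 equiv), Me3SiCl (3 equiv, present from the start), THF, −78 °C to −20 °C; pentane, filtration under Ar; used crude
Reagents that add atoms: chlorotrimethylsilane, C[Si](C)(C)Cl
Why: Kinetic γ-deprotonation of the β-methoxy enoate and α-deprotonation of the ketone, each trapped on oxygen, is the standard entry to Brassard-type silyl ketene acetal dienes and to silyl enol ethers. The internal quench at −78 °C should trap the chromanone enolate before it can open ring C by E1cB elimination.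

Step 11
Reactants: 16 (R)-2-methylbutanoic acid
Product: 18 (2R)-N-methoxy-N,2-dimethylbutanamide, via acyl imidazole 17 (not isolated)
Conditions: 1,1'-carbonyldiimidazole (1.1 equiv), CH2Cl2, 0 °C to rt; then MeNH(OMe)·HCl (1.2 equiv), rt
Reagents that add atoms: 1,1'-carbonyldiimidazole, O=C(n1ccnc1)n1ccnc1 (imidazole present only in 17); N,O-dimethylhydroxylamine hydrochloride, CNOC.Cl
Why: Weinreb amide formation through the acyl imidazole; no strong base and no ketene-prone acid chloride is involved, so the α-stereocentre should be retained.

Step 12
Reactants: 19 benzyl alcohol; 20 trichloroethylene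
Product: 21 benzyl (E)-1,2-dichlorovinyl ether
Conditions: KH, THF, 0 °C; then Cl2C=CHCl, −50 °C to rt
Reagents that add atoms: none
Why: Base-mediated substitution of a vinylic chloride of trichloroethylene by the alkoxide (elimination–addition), the established preparation of 1,2-dichlorovinyl ethers as alkoxyacetylide precursors.

Step 13
Reactants: 21 benzyl (E)-1,2-dichlorovinyl ether; 18 (2R)-N-methoxy-N,2-dimethylbutanamide
Product: 23 (4R)-1-(benzyloxy)-4-methylhex-1-yn-3-one, via lithium (benzyloxy)acetylide 22 (not isolated)
Conditions: n-BuLi (2.05 equiv), THF, −78 °C, 1 h; then 18 (0.9 equiv), −78 °C to −40 °C; sat. aq NH4Cl at −78 °C; work-up and chromatography below 10 °C, stored at −20 °C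
Reagents that add atoms: n-butyllithium, [Li]CCCC (lithium present only in 22)
Why: Dehydrochlorination and chlorine–lithium exchange by two equivalents of n-BuLi give the alkoxyacetylide, and its acylation by the Weinreb amide (Weinreb ketone synthesis) cannot over-add. The acetylide is too weak a base to deprotonate the amide α-carbon, and the cold, neutral work-up protects both the stereocentre and the heat-sensitive benzyl alkynyl ether.

Step 14
Reactants: 15 5,7-bis(benzyloxy)-8-{2-[methoxy(trimethylsilyloxy)methylidene]-3-methoxypent-3-en-1-yl}-2,2,6-trimethyl-4-(trimethylsilyloxy)-2H-chromene (geometry mixture); 23 (4R)-1-(benzyloxy)-4-methylhex-1-yn-3-one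
Product: 25 5,7-bis(benzyloxy)-8-{[4-(benzyloxy)-2-hydroxy-6-methoxy-5-methyl-3-[(2R)-2-methylbutanoyl]phenyl]methyl}-2,2,6-trimethylchroman-4-one, via cyclohexadiene cycloadduct 24 (not isolated)
Conditions: 15 (1.3 equiv), toluene (1 M), −20 °C to rt (never above 40 °C), dark, Ar; then 1 M HCl, THF, 0 °C
Reagents that add atoms: none
Why: Proposed new method: the closest known reaction type is the Diels–Alder/aromatisation of 1,3-dialkoxy-1-silyloxy dienes (Brassard-type) with acetylenic ketones and esters to give resorcinol monoethers; a β-alkoxy ynone has not been used as the two-carbon partner, and a hexasubstituted ring has not been made this way. The HOMO of 15 is largest at the methyl-bearing diene terminus (future a3) and the LUMO of the push–pull alkyne 23 at the benzyloxy-bearing β-carbon (future a2), so bond a2–a3 should lead in an asynchronous [4+2] transition state and the acetal carbon (a6) then joins the acyl-bearing carbon a1. Ring A thus closes as a six-membered carbocycle either by concerted [4+2] cycloaddition or, in the stepwise limit, by Mukaiyama–Michael addition followed by a 6-(enolendo)-exo-trig closure at the zwitterionic stage; both paths lead to 24. Dilute acid then expels methoxytrimethylsilane from the mixed ketal at a6, ring A aromatises to the a6 phenol, and the silyl enol ether of ring C reverts to the ketone. No stereocentre is created, since the two sp3 ring carbons of 24 vanish on aromatisation, and the (R)-centre should survive because no base is present and the acid contact is short and cold. Regioselectivity rests on the donor–acceptor matching, chemoselectivity on the much higher nucleophilicity of the ketene acetal compared with the aryl silyl enol ether, and the 40 °C ceiling keeps the benzyl alkynyl ether from sigmatropic rearrangement.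

Step 15
Reactants: 25 5,7-bis(benzyloxy)-8-{[4-(benzyloxy)-2-hydroxy-6-methoxy-5-methyl-3-[(2R)-2-methylbutanoyl]phenyl]methyl}-2,2,6-trimethylchroman-4-one
Product: 26 5,7-dihydroxy-8-{[2,4-dihydroxy-6-methoxy-5-methyl-3-[(2R)-2-methylbutanoyl]phenyl]methyl}-2,2,6-trimethylchroman-4-one (the target)
Conditions: H2 (1 atm), Pd/C (10% palladium on carbon), EtOAc, rt
Reagents that add atoms: none
Why: Catalytic hydrogenolysis of three aryl benzyl ethers under neutral conditions; the methyl ether, the diarylmethane, the two oxygen-flanked aryl ketones and the α-stereocentre should not be affected.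

## Compound list

1 | 2,6-dimethoxytoluene | COc1cccc(OC)c1C | starting material
2 | 2-(3,5-dimethoxy-4-methylphenyl)-4,4,5,5-tetramethyl-1,3,2-dioxaborolane | COc1cc(cc(OC)c1C)B1OC(C)(C)C(C)(C)O1 | intermediate (not isolated)
3 | 3,5-dimethoxy-4-methylphenol | COc1cc(O)cc(OC)c1C | intermediate
4 | 3-methylbut-2-enoic acid | CC(C)=CC(=O)O | starting material
5 | 5,7-dimethoxy-2,2,6-trimethylchroman-4-one | COc1cc2OC(C)(C)CC(=O)c2c(OC)c1C | intermediate
6 | 5,7-dihydroxy-2,2,6-trimethylchroman-4-one | Cc1c(O)cc2OC(C)(C)CC(=O)c2c1O | intermediate
7 | 5,7-dihydroxy-2,2,6-trimethyl-4-oxochromane-8-carbaldehyde | O=Cc1c(O)c(C)c(O)c2c1OC(C)(C)CC2=O | intermediate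
8 | 5,7-bis(benzyloxy)-2,2,6-trimethyl-4-oxochromane-8-carbaldehyde | O=Cc1c(OCc2ccccc2)c(C)c(OCc2ccccc2)c2c1OC(C)(C)CC2=O | intermediate
9 | 5,7-bis(benzyloxy)-8-(hydroxymethyl)-2,2,6-trimethylchroman-4-one | OCc1c(OCc2ccccc2)c(C)c(OCc2ccccc2)c2c1OC(C)(C)CC2=O | intermediate
10 | 5,7-bis(benzyloxy)-8-(chloromethyl)-2,2,6-trimethylchroman-4-one | ClCc1c(OCc2ccccc2)c(C)c(OCc2ccccc2)c2c1OC(C)(C)CC2=O | intermediate
11 | methyl 3-oxopentanoate | CCC(=O)CC(=O)OC | starting material
12 | methyl 2-{[5,7-bis(benzyloxy)-2,2,6-trimethyl-4-oxochroman-8-yl]methyl}-3-oxopentanoate (racemic) | CCC(=O)C(Cc1c(OCc2ccccc2)c(C)c(OCc2ccccc2)c2c1OC(C)(C)CC2=O)C(=O)OC | intermediate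
13 | methyl 2-{[5,7-bis(benzyloxy)-2,2,6-trimethyl-4-oxochroman-8-yl]methyl}-3,3-dimethoxypentanoate | CCC(OC)(OC)C(Cc1c(OCc2ccccc2)c(C)c(OCc2ccccc2)c2c1OC(C)(C)CC2=O)C(=O)OC | intermediate (not isolated)
14 | methyl 2-{[5,7-bis(benzyloxy)-2,2,6-trimethyl-4-oxochroman-8-yl]methyl}-3-methoxypent-2-enoate (E/Z mixture) | CCC(OC)=C(Cc1c(OCc2ccccc2)c(C)c(OCc2ccccc2)c2c1OC(C)(C)CC2=O)C(=O)OC | intermediate
15 | 5,7-bis(benzyloxy)-8-{2-[methoxy(trimethylsilyloxy)methylidene]-3-methoxypent-3-en-1-yl}-2,2,6-trimethyl-4-(trimethylsilyloxy)-2H-chromene (geometry mixture) | COC(O[Si](C)(C)C)=C(Cc1c(OCc2ccccc2)c(C)c(OCc2ccccc2)c2c1OC(C)(C)C=C2O[Si](C)(C)C)C(OC)=CC | intermediate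
16 | (R)-2-methylbutanoic acid | CC[C@@H](C)C(=O)O | starting material
17 | (2R)-1-(1H-imidazol-1-yl)-2-methylbutan-1-one | CC[C@@H](C)C(=O)n1ccnc1 | intermediate (not isolated)
18 | (2R)-N-methoxy-N,2-dimethylbutanamide | CC[C@@H](C)C(=O)N(C)OC | intermediate
19 | benzyl alcohol | OCc1ccccc1 | starting material
20 | trichloroethylene | ClC=C(Cl)Cl | starting material
21 | benzyl (E)-1,2-dichlorovinyl ether | Cl/C=C(/Cl)OCc1ccccc1 | intermediate
22 | lithium (benzyloxy)acetylide | [Li]C#COCc1ccccc1 | intermediate (not isolated)
23 | (4R)-1-(benzyloxy)-4-methylhex-1-yn-3-one | CC[C@@H](C)C(=O)C#COCc1ccccc1 | intermediate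
24 | 2-(benzyloxy)-5-({5,7-bis(benzyloxy)-2,2,6-trimethyl-4-(trimethylsilyloxy)-2H-chromen-8-yl}methyl)-4,6-dimethoxy-3-methyl-1-[(2R)-2-methylbutanoyl]-6-(trimethylsilyloxy)cyclohexa-1,4-diene (diastereomer mixture at C3 and C6) | CC[C@@H](C)C(=O)C1=C(OCc2ccccc2)C(C)C(OC)=C(Cc2c(OCc3ccccc3)c(C)c(OCc3ccccc3)c3c2OC(C)(C)C=C3O[Si](C)(C)C)C1(OC)O[Si](C)(C)C | intermediate (not isolated)
25 | 5,7-bis(benzyloxy)-8-{[4-(benzyloxy)-2-hydroxy-6-methoxy-5-methyl-3-[(2R)-2-methylbutanoyl]phenyl]methyl}-2,2,6-trimethylchroman-4-one | CC[C@@H](C)C(=O)c1c(OCc2ccccc2)c(C)c(OC)c(Cc2c(OCc3ccccc3)c(C)c(OCc3ccccc3)c3c2OC(C)(C)CC3=O)c1O | intermediate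
26 | 5,7-dihydroxy-8-{[2,4-dihydroxy-6-methoxy-5-methyl-3-[(2R)-2-methylbutanoyl]phenyl]methyl}-2,2,6-trimethylchroman-4-one (CNP0303209.1) | CC[C@@H](C)C(=O)c1c(O)c(C)c(OC)c(Cc2c(O)c(C)c(O)c3c2OC(C)(C)CC3=O)c1O | target

## Step count and least certain steps

Total step count: 15. Longest linear sequence: 12 steps (steps 1–10, 14 and 15); the ynone branch (steps 11 and 13, fed by step 12) joins at step 14.

**Step 14 (bears the label "Proposed new method:").**
- What may go wrong: the push–pull alkyne may be too weak an acceptor for a thermal reaction below 40 °C. The diene would then be lost by slow hydrolysis or silyl transfer, 23 would drain away by sigmatropic rearrangement, or the diene would add to the ynone carbonyl instead of the β-carbon. Crowding at the a1–a6 bond may also stall ring closure after the first bond.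
- Fallback (known chemistry only): it sets out from 3, 16 and 10 and rejoins the route at 26. Friedel–Crafts acylation of 3 with 16, activated by trifluoroacetic anhydride at 0 °C to rt, should give (2R)-1-(6-hydroxy-2,4-dimethoxy-3-methylphenyl)-2-methylbutan-1-one F1; the two ortho carbons of 3 are equivalent. Chelation-controlled cleavage by BCl3 (CH2Cl2, −78 °C to 0 °C) of the one methoxy group ortho to the ketone should give (2R)-1-(2,6-dihydroxy-4-methoxy-3-methylphenyl)-2-methylbutan-1-one F2, the complete ring A with one free carbon. Friedel–Crafts benzylation of that carbon with 10 (ZnCl2, CH2Cl2, 0 °C) should give 5,7-bis(benzyloxy)-8-{[2,4-dihydroxy-6-methoxy-5-methyl-3-[(2R)-2-methylbutanoyl]phenyl]methyl}-2,2,6-trimethylchroman-4-one F3, and hydrogenolysis as in step 15 leads to 26. The enantiomeric purity would have to be checked after the acidic acylation.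

**Step 10.**
- What may go wrong: E1cB opening of ring C through the lithium enolate before silylation, incomplete γ-deprotonation of the hindered enoate, or hydrolysis of the ketene acetal during isolation.
- Fallback: it sets out from 14 and rejoins at 25. The ketone is masked first without any lithium enolate, by soft enolisation with tert-butyldimethylsilyl triflate and Et3N (CH2Cl2, 0 °C), giving methyl 2-({5,7-bis(benzyloxy)-4-[(tert-butyldimethylsilyl)oxy]-2,2,6-trimethyl-2H-chromen-8-yl}methyl)-3-methoxypent-2-enoate F4, which can be purified. A single equivalent of LDA with Me3SiCl then gives 5,7-bis(benzyloxy)-4-[(tert-butyldimethylsilyl)oxy]-8-{2-[methoxy(trimethylsilyloxy)methylidene]-3-methoxypent-3-en-1-yl}-2,2,6-trimethyl-2H-chromene F5, which is combined with 23 as in step 14; aqueous acid work-up returns the ketone and gives 25.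

**Step 13.**
- What may go wrong: sigmatropic rearrangement or oligomerisation of the benzyl alkynyl ether during isolation, or attack of residual n-BuLi on the amide.
- Fallback: it sets out from 18 and rejoins at 26. Commercial ethoxyethyne F6 is lithiated and acylated with 18 to give the thermally robust (4R)-1-ethoxy-4-methylhex-1-yn-3-one F7. Annulation with 15, which may now be heated, should give 5,7-bis(benzyloxy)-8-{[4-ethoxy-2-hydroxy-6-methoxy-5-methyl-3-[(2R)-2-methylbutanoyl]phenyl]methyl}-2,2,6-trimethylchroman-4-one F8. Excess BCl3 (CH2Cl2, −78 °C to 0 °C) should then cleave the ethyl ether ortho to the ketone together with the two benzyl ethers and spare the para methyl ether, giving 26. Selectivity against the a4 methyl ether is the weak point of this variant.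

**Step 9.**
- What may go wrong: slow or incomplete conversion of the hindered α-substituted keto ester, stalling at the ketal stage, or acid-promoted retro-Claisen cleavage.
- Fallback: it sets out from 11 and 10 and rejoins at 15. 11 is first converted with HC(OMe)3 and acid into methyl (E)-3-methoxypent-2-enoate F9. Its lithium dienolate (LDA, THF/DMPU, −78 °C) is alkylated at the α-carbon with 10 to give methyl 2-{[5,7-bis(benzyloxy)-2,2,6-trimethyl-4-oxochroman-8-yl]methyl}-3-methoxypent-3-enoate F10. Under the conditions of step 10 this gives the same dienolate and hence 15.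

**Step 3.**
- What may go wrong: Lewis-acid opening of the tertiary aryl ether of ring C followed by reclosure on the newly freed C5 oxygen, which would scramble the 6-methyl and 8-methyl patterns; or incomplete cleavage of the C7 methyl ether.
- Fallback: it sets out from 4 and rejoins at 6. Purchased 2-methylphloroglucinol F11 is condensed with 4 in Eaton's reagent. This should give 6 together with 5,7-dihydroxy-2,2,8-trimethylchroman-4-one F12, from which 6 is separated by chromatography or crystallisation and assigned by long-range NMR correlations. The route is two steps shorter but loses material to the regioisomer.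

## Further compounds

F1 | step 14 | (2R)-1-(6-hydroxy-2,4-dimethoxy-3-methylphenyl)-2-methylbutan-1-one | CC[C@@H](C)C(=O)c1c(O)cc(OC)c(C)c1OC
F2 | step 14 | (2R)-1-(2,6-dihydroxy-4-methoxy-3-methylphenyl)-2-methylbutan-1-one | CC[C@@H](C)C(=O)c1c(O)cc(OC)c(C)c1O
F3 | step 14 | 5,7-bis(benzyloxy)-8-{[2,4-dihydroxy-6-methoxy-5-methyl-3-[(2R)-2-methylbutanoyl]phenyl]methyl}-2,2,6-trimethylchroman-4-one | CC[C@@H](C)C(=O)c1c(O)c(C)c(OC)c(Cc2c(OCc3ccccc3)c(C)c(OCc3ccccc3)c3c2OC(C)(C)CC3=O)c1O
F4 | step 10 | methyl 2-({5,7-bis(benzyloxy)-4-[(tert-butyldimethylsilyl)oxy]-2,2,6-trimethyl-2H-chromen-8-yl}methyl)-3-methoxypent-2-enoate | CCC(OC)=C(Cc1c(OCc2ccccc2)c(C)c(OCc2ccccc2)c2c1OC(C)(C)C=C2O[Si](C)(C)C(C)(C)C)C(=O)OC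
F5 | step 10 | 5,7-bis(benzyloxy)-4-[(tert-butyldimethylsilyl)oxy]-8-{2-[methoxy(trimethylsilyloxy)methylidene]-3-methoxypent-3-en-1-yl}-2,2,6-trimethyl-2H-chromene | COC(O[Si](C)(C)C)=C(Cc1c(OCc2ccccc2)c(C)c(OCc2ccccc2)c2c1OC(C)(C)C=C2O[Si](C)(C)C(C)(C)C)C(OC)=CC
F6 | step 13 | ethoxyethyne | CCOC#C
F7 | step 13 | (4R)-1-ethoxy-4-methylhex-1-yn-3-one | CC[C@@H](C)C(=O)C#COCC
F8 | step 13 | 5,7-bis(benzyloxy)-8-{[4-ethoxy-2-hydroxy-6-methoxy-5-methyl-3-[(2R)-2-methylbutanoyl]phenyl]methyl}-2,2,6-trimethylchroman-4-one | CC[C@@H](C)C(=O)c1c(OCC)c(C)c(OC)c(Cc2c(OCc3ccccc3)c(C)c(OCc3ccccc3)c3c2OC(C)(C)CC3=O)c1O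
F9 | step 9 | methyl (E)-3-methoxypent-2-enoate | CC/C(OC)=C\C(=O)OC
F10 | step 9 | methyl 2-{[5,7-bis(benzyloxy)-2,2,6-trimethyl-4-oxochroman-8-yl]methyl}-3-methoxypent-3-enoate | CC=C(OC)C(Cc1c(OCc2ccccc2)c(C)c(OCc2ccccc2)c2c1OC(C)(C)CC2=O)C(=O)OC
F11 | step 3 | 2-methylphloroglucinol | Cc1c(O)cc(O)cc1O
F12 | step 3 | 5,7-dihydroxy-2,2,8-trimethylchroman-4-one | Cc1c(O)cc(O)c2c1OC(C)(C)CC2=O
A1 | alternative 1 | 3,5-bis(benzyloxy)-2-{2,4-bis(benzyloxy)-6-methoxy-5-methyl-3-[(2R)-2-methylbutanoyl]benzyl}-4-methylphenol | Oc1cc(OCc2ccccc2)c(C)c(OCc2ccccc2)c1Cc1c(OCc2ccccc2)c(C(=O)[C@H](C)CC)c(OCc2ccccc2)c(C)c1OC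
A2 | alternative 1 | 3-(benzyloxy)-4-{2,4-bis(benzyloxy)-6-methoxy-5-methyl-3-[(2R)-2-methylbutanoyl]benzyl}-2-methylcyclobut-2-en-1-one | O=C1C(C)=C(OCc2ccccc2)C1Cc1c(OCc2ccccc2)c(C(=O)[C@H](C)CC)c(OCc2ccccc2)c(C)c1OC
A3 | alternative 1 | benzyl ethynyl ether | C#COCc1ccccc1
A4 | alternative 2 | 5-[2,4-bis(benzyloxy)-6-methoxy-5-methylphenyl]-1-methoxy-2-methyl-1,3-bis(trimethylsilyloxy)penta-1,3-diene | COC(O[Si](C)(C)C)=C(C)C(O[Si](C)(C)C)=CCc1c(OCc2ccccc2)cc(OCc2ccccc2)c(C)c1OC
A5 | alternative 2 | 5-bromo-2,2-dimethyl-2,3-dihydro-4H-pyran-4-one | CC1(C)CC(=O)C(Br)=CO1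
A6 | alternative 2 | 8-[2,4-bis(benzyloxy)-6-methoxy-5-methylbenzyl]-5,7-dihydroxy-2,2,6-trimethylchroman-4-one | COc1c(C)c(OCc2ccccc2)cc(OCc2ccccc2)c1Cc1c(O)c(C)c(O)c2c1OC(C)(C)CC2=O
A7 | alternative 3 | 3-(benzyloxy)-2-methylcyclobut-2-en-1-one | CC1=C(OCc2ccccc2)CC1=O
A8 | alternative 3 | 5,7-bis(benzyloxy)-8-(3-methoxyprop-2-yn-1-yl)-2,2,6-trimethylchroman-4-one | COC#CCc1c(OCc2ccccc2)c(C)c(OCc2ccccc2)c2c1OC(C)(C)CC2=O
A9 | alternative 3 | 5,7-bis(benzyloxy)-8-[4-(benzyloxy)-2-hydroxy-6-methoxy-5-methylbenzyl]-2,2,6-trimethylchroman-4-one | c1c(OCc2ccccc2)c(C)c(OC)c(Cc2c(OCc3ccccc3)c(C)c(OCc3ccccc3)c3c2OC(C)(C)CC3=O)c1O
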